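## Retrosynthetic overview

1. Target 17 ⇐ epoxy alcohol 16 (Mitsunobu inversion at C5 with angelic acid) ⇐ cyclohexenol 15 (hydroxyl-directed epoxidation) ⇐ enone 14 (Luche reduction) ⇐ hydroxy enone 12 (Mitsunobu inversion at C6) ⇐ silyl dienol ether 9 (Rubottom oxidation).
2. Key disconnection C8–C9: [2,3]-Wittig rearrangement of bis-allylic ether 6. C8 reacts as an α-alkoxy allyl carbanion (a carbinol carbon with reversed polarity) and attacks the vinyl terminus of a 1,1-dimethylallyl ether. This sets C8, delivers the linear prenyl group, and the alkoxide is trapped in the flask as the acetate.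
3. Ether 6 ⇐ allylic chloride 3 + 2-methylbut-3-en-2-ol (Williamson); 3 ⇐ (R)-carvone by ene-type chlorination and silyl dienol ether formation.
4. Rings: the carbocycle and C1 are bought with (R)-carvone; the only ring made is the oxirane, in step 8.

Assumption 1: locants in the text follow bisabolane numbering. Ring C1 bears the side chain, C2 is CH2, C3/C4 are the oxirane carbons (methyl on C4), C5 and C6 carry the angelates; side chain is C7(=C14H2), C8 (carbinol), C9, C10=C11. The target is (1S,3S,4S,5S,6R,8S): C6–O and the oxirane oxygen are cis to the side chain, C5–O is trans.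

Assumption 2: the sense of induction of the chiral ligand in step 4 is taken as written and must be confirmed on the first run; both antipodes of the ligand are sold.

## Route

Step 1
Reactants: 1 (R)-(−)-carvone
Product: 2 (5R)-5-(3-chloroprop-1-en-2-yl)-2-methylcyclohex-2-en-1-one (10-chlorocarvone)
Conditions: Ca(OCl)2, CO2 (dry ice), CH2Cl2/H2O, 0 °C
Reagents that add atoms: calcium hypochlorite, [Ca+2].[O-]Cl.[O-]Cl
Why: Ene-type allylic chlorination by hypochlorous acid attacks only the electron-rich 1,1-disubstituted isopropenyl alkene and not the enone, shifting the double bond to give the 2-substituted allyl chloride while C1 is untouched.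

Step 2
Reactants: 2 10-chlorocarvone
Product: 3 tert-butyl{[(3R)-3-(3-chloroprop-1-en-2-yl)-6-methylcyclohexa-1,5-dien-1-yl]oxy}dimethylsilane
Conditions: TBSOTf, Et3N, CH2Cl2, 0 °C, 30 min
Reagents that add atoms: tert-butyldimethylsilyl trifluoromethanesulfonate, CC(C)(C)[Si](C)(C)OS(=O)(=O)C(F)(F)F
Why: Soft enolisation (silyl triflate/amine) removes the C6 proton to give the 2-silyloxy-1,3-diene, which masks the ketone against the bases of steps 3 and 4 (no γ-enolate, so no intramolecular alkylation to a bicyclo[2.2.2]octenone) and is the handle for the Rubottom oxidation in step 5.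

Step 3
Reactants: 3 allylic chloride; 4 2-methylbut-3-en-2-ol
Product: 6 tert-butyl(dimethyl){[(3R)-6-methyl-3-{3-[(2-methylbut-3-en-2-yl)oxy]prop-1-en-2-yl}cyclohexa-1,5-dien-1-yl]oxy}silane, via sodium 2-methylbut-3-en-2-olate 5 (not isolated)
Conditions: 4 (2 equiv), NaH, THF, 0 °C; then 3, Bu4NI (10 mol %), 0 °C → rt
Reagents that add atoms: none
Why: Williamson ether synthesis in which the tertiary alkoxide displaces the unhindered primary allylic chloride (SN2 and SN2' give the same product because the allyl termini are equivalent), with iodide catalysis and no enolisable ketone present.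

Step 4
Reactants: 6 bis-allylic ether
Product: 9 (3S)-2-[(1R)-3-{[tert-butyl(dimethyl)silyl]oxy}-4-methylcyclohexa-2,4-dien-1-yl]-6-methylhepta-1,5-dien-3-yl acetate, via C8-lithiated ether 7 (not isolated), via lithium C8-alkoxide 8 (not isolated)
Conditions: t-BuLi (1.3 equiv), 2,2-bis[(4S)-4-isopropyl-4,5-dihydrooxazol-2-yl]propane (1.5 equiv), hexane/Et2O, −78 °C, 3 h; then Ac2O, −78 → 0 °C
Reagents that add atoms: acetic anhydride, CC(=O)OC(C)=O
Why: Proposed new method: the t-BuLi·bis(oxazoline) complex removes a C8–H (oxygen-directed and kinetically favoured over the hindered, doubly allylic C1–H) to give the α-alkoxy allyllithium 7, which attacks the terminal vinyl carbon of the 1,1-dimethylallyl group through the five-membered envelope transition state of a [2,3]-Wittig rearrangement; the quaternary ether carbon leaves no second deprotonation site and the shift can only deliver the linear prenyl group, the chiral ligand on lithium selects the carbanion face so that C8 forms as (S), and alkoxide 8 is acetylated in the flask; the closest known reactions are [2,3]-Wittig rearrangements of bis-allylic ethers of tertiary allylic alcohols and alkyllithium/bis(oxazoline)-mediated enantioselective [2,3]-Wittig rearrangements, here extended to reagent control beside a remote ring stereocentre.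

Step 5
Reactants: 9 silyl dienol ether acetate
Product: 12 (3S)-2-[(1S,2S)-2-hydroxy-4-methyl-3-oxocyclohex-4-en-1-yl]-6-methylhepta-1,5-dien-3-yl acetate, via silyloxy epoxide 10 (not isolated), via 6-silyloxy enone 11 (not isolated)
Conditions: mCPBA (1.05 equiv), NaHCO3, CH2Cl2, −40 °C; then HF·pyridine, THF, 0 °C
Reagents that add atoms: mCPBA, O=C(OO)c1cccc(Cl)c1
Why: Rubottom oxidation, in which the silyl enol ether bond C5=C6 (far more nucleophilic than the prenyl or the acetate-deactivated alkene) is epoxidised on the face opposite the adjacent C1 side chain, the silyl group shifts to give 11, and fluoride releases the 6-hydroxy enone with the hydroxyl trans to the side chain.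

Step 6
Reactants: 12 trans-6-hydroxy enone; 13 angelic acid
Product: 14 (1R,6S)-6-[(3S)-3-acetoxy-6-methylhepta-1,5-dien-2-yl]-3-methyl-2-oxocyclohex-3-en-1-yl (2Z)-2-methylbut-2-enoate
Conditions: PPh3, DIAD, toluene, 0 °C → rt
Reagents that add atoms: none
Why: Mitsunobu esterification displaces the activated α-keto hydroxyl by angelate with clean SN2 inversion (the adjacent carbonyl accelerates the displacement), placing the C6 angelate cis to the side chain, and the neutral conditions avoid the base-promoted Z-to-E isomerisation of angelates to tiglates.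

Step 7
Reactants: 14 cis-6-angeloyloxy enone
Product: 15 (1R,2S,6S)-6-[(3S)-3-acetoxy-6-methylhepta-1,5-dien-2-yl]-2-hydroxy-3-methylcyclohex-3-en-1-yl (2Z)-2-methylbut-2-enoate
Conditions: NaBH4, CeCl3·7H2O, MeOH, −78 °C; AcOH quench
Reagents that add atoms: none
Why: Luche 1,2-reduction in which hydride attacks C5 anti to the pseudo-axial C6 acyloxy group (polar Felkin–Anh and steric control agree), giving the allylic alcohol cis to the C6 angelate and to the side chain, while the cold acidic quench prevents acyl migration.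

Step 8
Reactants: 15 all-cis cyclohexenol
Product: 16 (1R,2R,3R,4S,6S)-4-[(3S)-3-acetoxy-6-methylhepta-1,5-dien-2-yl]-2-hydroxy-1-methyl-7-oxabicyclo[4.1.0]heptan-3-yl (2Z)-2-methylbut-2-enoate
Conditions: VO(acac)2 (5 mol %), t-BuOOH (decane solution, 1.5 equiv), CH2Cl2, 0 °C → rt
Reagents that add atoms: tert-butyl hydroperoxide, CC(C)(C)OO
Why: Hydroxyl-directed vanadium-catalysed epoxidation delivers oxygen from the vanadium alkoxide of the C5 hydroxyl to the syn face of C3=C4 only (oxirane cis to C5–OH, C6–O and the side chain), and the C7=C14 and C10=C11 alkenes, which have no free allylic hydroxyl, are not touched.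

Step 9
Reactants: 16 epoxy alcohol; 13 angelic acid
Product: 17 (1S,2S,3R,4S,6S)-4-[(3S)-3-acetoxy-6-methylhepta-1,5-dien-2-yl]-1-methyl-7-oxabicyclo[4.1.0]heptane-2,3-diyl bis[(2Z)-2-methylbut-2-enoate]
Conditions: PPh3, DIAD, toluene, 0 → 40 °C
Reagents that add atoms: none
Why: Mitsunobu esterification inverts C5 by SN2 attack of angelate on the face anti to the oxirane oxygen, giving the trans-5,6-diester; the C6 ester and the oxirane oxygen are both cis to the leaving group and so cannot participate.

## Compound list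

1 | (R)-(−)-carvone, (5R)-2-methyl-5-(prop-1-en-2-yl)cyclohex-2-en-1-one | C=C(C)[C@@H]1CC=C(C)C(=O)C1 | starting material
2 | (5R)-5-(3-chloroprop-1-en-2-yl)-2-methylcyclohex-2-en-1-one (10-chlorocarvone) | C=C(CCl)[C@@H]1CC=C(C)C(=O)C1 | intermediate
3 | tert-butyl{[(3R)-3-(3-chloroprop-1-en-2-yl)-6-methylcyclohexa-1,5-dien-1-yl]oxy}dimethylsilane | C=C(CCl)[C@@H]1CC=C(C)C(O[Si](C)(C)C(C)(C)C)=C1 | intermediate
4 | 2-methylbut-3-en-2-ol | C=CC(C)(C)O | starting material
5 | sodium 2-methylbut-3-en-2-olate | C=CC(C)(C)[O-].[Na+] | intermediate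
6 | tert-butyl(dimethyl){[(3R)-6-methyl-3-{3-[(2-methylbut-3-en-2-yl)oxy]prop-1-en-2-yl}cyclohexa-1,5-dien-1-yl]oxy}silane | C=C(COC(C)(C)C=C)[C@@H]1CC=C(C)C(O[Si](C)(C)C(C)(C)C)=C1 | intermediate
7 | C8-lithiated ether (6 with lithium on the OCH carbon; α-alkoxy allyllithium, configurationally labile) | C=C(C([Li])OC(C)(C)C=C)[C@@H]1CC=C(C)C(O[Si](C)(C)C(C)(C)C)=C1 | intermediate
8 | lithium (3S)-2-[(1R)-3-{[tert-butyl(dimethyl)silyl]oxy}-4-methylcyclohexa-2,4-dien-1-yl]-6-methylhepta-1,5-dien-3-olate | C=C([C@H](CC=C(C)C)[O-])[C@@H]1CC=C(C)C(O[Si](C)(C)C(C)(C)C)=C1.[Li+] | intermediate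
9 | (3S)-2-[(1R)-3-{[tert-butyl(dimethyl)silyl]oxy}-4-methylcyclohexa-2,4-dien-1-yl]-6-methylhepta-1,5-dien-3-yl acetate | C=C([C@H](CC=C(C)C)OC(C)=O)[C@@H]1CC=C(C)C(O[Si](C)(C)C(C)(C)C)=C1 | intermediate
10 | silyloxy epoxide (9 with the C5=C6 enol ether bond epoxidised; oxirane oxygen trans to the C1 side chain) | C=C([C@H](CC=C(C)C)OC(C)=O)[C@@H]1CC=C(C)[C@@]2(O[Si](C)(C)C(C)(C)C)O[C@@H]12 | intermediate
11 | (3S)-2-[(1S,2S)-2-{[tert-butyl(dimethyl)silyl]oxy}-4-methyl-3-oxocyclohex-4-en-1-yl]-6-methylhepta-1,5-dien-3-yl acetate | C=C([C@H](CC=C(C)C)OC(C)=O)[C@@H]1CC=C(C)C(=O)[C@H]1O[Si](C)(C)C(C)(C)C | intermediate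
12 | (3S)-2-[(1S,2S)-2-hydroxy-4-methyl-3-oxocyclohex-4-en-1-yl]-6-methylhepta-1,5-dien-3-yl acetate (6-OH trans to the side chain) | C=C([C@H](CC=C(C)C)OC(C)=O)[C@@H]1CC=C(C)C(=O)[C@H]1O | intermediate
13 | angelic acid, (2Z)-2-methylbut-2-enoic acid | C/C=C(/C)C(=O)O | starting material
14 | (1R,6S)-6-[(3S)-3-acetoxy-6-methylhepta-1,5-dien-2-yl]-3-methyl-2-oxocyclohex-3-en-1-yl (2Z)-2-methylbut-2-enoate | C=C([C@H](CC=C(C)C)OC(C)=O)[C@@H]1CC=C(C)C(=O)[C@@H]1OC(=O)/C(C)=C\C | intermediate
15 | (1R,2S,6S)-6-[(3S)-3-acetoxy-6-methylhepta-1,5-dien-2-yl]-2-hydroxy-3-methylcyclohex-3-en-1-yl (2Z)-2-methylbut-2-enoate | C=C([C@H](CC=C(C)C)OC(C)=O)[C@@H]1CC=C(C)[C@H](O)[C@@H]1OC(=O)/C(C)=C\C | intermediate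
16 | (1R,2R,3R,4S,6S)-4-[(3S)-3-acetoxy-6-methylhepta-1,5-dien-2-yl]-2-hydroxy-1-methyl-7-oxabicyclo[4.1.0]heptan-3-yl (2Z)-2-methylbut-2-enoate | C=C([C@H](CC=C(C)C)OC(C)=O)[C@@H]1C[C@@H]2O[C@]2(C)[C@H](O)[C@@H]1OC(=O)/C(C)=C\C | intermediate
17 | (1S,2S,3R,4S,6S)-4-[(3S)-3-acetoxy-6-methylhepta-1,5-dien-2-yl]-1-methyl-7-oxabicyclo[4.1.0]heptane-2,3-diyl bis[(2Z)-2-methylbut-2-enoate] (CNP0188566.1) | C=C([C@H](CC=C(C)C)OC(C)=O)[C@@H]1C[C@@H]2O[C@]2(C)[C@@H](OC(=O)/C(C)=C\C)[C@@H]1OC(=O)/C(C)=C\C | target

## Step count and risks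

Total step count: 9. Longest linear sequence: 9 steps from (R)-carvone 1 (compounds 4 and 13 are bought).

The three steps most likely to fail:

**Step 4 (ligand-controlled [2,3]-Wittig rearrangement).** The risks are modest diastereoselectivity at C8, competing deprotonation at C1–H, and [1,2]-shift. The fallback sets out from 6 and comes back at 9, and moves the control of C8 from the rearrangement to a reagent-controlled ketone reduction. Ether 6 is rearranged without ligand (n-BuLi, THF, −78 °C, NH4Cl quench) to the C8-epimeric allylic alcohols F1. These are oxidised with Dess–Martin periodinane buffered with pyridine to the cross-conjugated dienone F2. Reduction with (R)-Me-CBS oxazaborolidine ((3aR)-1-methyl-3,3-diphenyltetrahydro-3H-pyrrolo[1,2-c][1,3,2]oxazaborole) and catecholborane in toluene at −78 °C treats the branched vinyl group as the large substituent and gives the (8S)-alcohol F3. Acetylation (Ac2O, Et3N, DMAP) returns 9.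

**Step 9 (Mitsunobu at the hindered C5 carbinol, next to the quaternary oxirane carbon).** The risks are no reaction or elimination. The fallback sets out from 16 and comes back at 17, and separates activation from displacement. Alcohol 16 is converted with Tf2O and pyridine in CH2Cl2 at −30 °C into the C5 triflate F6. This is displaced with inversion by the cesium angelate F5 described in the next fallback, with 18-crown-6 in toluene at rt, giving 17.

**Step 6 (Mitsunobu on the α-hydroxy ketone with angelic acid).** The risks are sluggish displacement next to the branched C1 and loss of angelate geometry. The fallback sets out from 9 and comes back at 14, replacing oxidation/Mitsunobu by halogenation/carboxylate displacement. Silyl dienol ether 9 is brominated with NBS in THF at −78 °C, anti to the side chain, to give the trans-6-bromo enone F4. Cesium angelate F5, made from 13 and Cs2CO3, displaces the α-keto bromide in DMF at 0 °C with SN2 inversion to give 14 directly.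

## Further compounds

F1 | step 4 | 2-[(1R)-3-{[tert-butyl(dimethyl)silyl]oxy}-4-methylcyclohexa-2,4-dien-1-yl]-6-methylhepta-1,5-dien-3-ol (mixture of C8 epimers) | C=C(C(O)CC=C(C)C)[C@@H]1CC=C(C)C(O[Si](C)(C)C(C)(C)C)=C1
F2 | step 4 | 2-[(1R)-3-{[tert-butyl(dimethyl)silyl]oxy}-4-methylcyclohexa-2,4-dien-1-yl]-6-methylhepta-1,5-dien-3-one | C=C(C(=O)CC=C(C)C)[C@@H]1CC=C(C)C(O[Si](C)(C)C(C)(C)C)=C1
F3 | step 4 | (3S)-2-[(1R)-3-{[tert-butyl(dimethyl)silyl]oxy}-4-methylcyclohexa-2,4-dien-1-yl]-6-methylhepta-1,5-dien-3-ol | C=C([C@H](CC=C(C)C)O)[C@@H]1CC=C(C)C(O[Si](C)(C)C(C)(C)C)=C1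
F4 | step 6 | (3S)-2-[(1S,2S)-2-bromo-4-methyl-3-oxocyclohex-4-en-1-yl]-6-methylhepta-1,5-dien-3-yl acetate (bromine trans to the side chain) | C=C([C@H](CC=C(C)C)OC(C)=O)[C@@H]1CC=C(C)C(=O)[C@H]1Br
F5 | step 6 | cesium (2Z)-2-methylbut-2-enoate (cesium angelate) | [Cs+].[O-]C(=O)/C(C)=C\C
F6 | step 9 | C5 trifluoromethanesulfonate of 16 (triflate cis to the oxirane oxygen and to the C6 angelate) | C=C([C@H](CC=C(C)C)OC(C)=O)[C@@H]1C[C@@H]2O[C@]2(C)[C@H](OS(=O)(=O)C(F)(F)F)[C@@H]1OC(=O)/C(C)=C\C
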